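## Structural features

The target is a C30H50 hydrocarbon of C2 symmetry: two trans-fused octahydronaphthalene (drim-8-ene) units, numbered as drimanes with primes for the second half, are joined through a CH2–CH2 bridge (C11–C11') between C9 and C9'. In each half, ring A (C1–C5, C10) carries the gem-dimethyl group at C4, and ring B (C5–C10) holds a tetrasubstituted C8=C9 alkene with a methyl group on C8 and the bridge on C9. The only stereocentres are the ring-fusion pairs: the CH at C5 and the methyl-bearing quaternary C10 are adjacent, trans, and S at all four positions. There is no heteroatom and nothing to protect; the fragile elements are the electron-rich tetrasubstituted alkenes, which under acid can migrate, trigger hydride or methyl shifts, or attack the other half and close a fifth ring. The real difficulty is twofold: C10 is a quaternary centre bonded to an alkene carbon, and the two stereochemical pairs are remote (C5 and C5' lie seven bonds apart through the bridge and eleven bonds apart in the open-chain intermediates) with no functional group between them, so they must be set in the same absolute sense by reagent control, and a meso diastereomer would be very hard to remove. The key step exploits C5: it is a CH that carries the C6–C7–C8=C9 chain and is β to C1, so with a carbonyl at C1 it is the β-carbon of a 2,4,4-trimethylcyclohexenone. Once C5 is fixed, a trans ring closure onto a C10 cation fixes C10 as well.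

## Logic of the disconnections

**15 to 14.** The C9–C10 and C9'–C10' bonds are cut. Each joins a quaternary carbon to an alkene carbon, which is the bond a cation–olefin closure makes. Both B rings open and both quaternary stereocentres disappear, leaving one stereocentre (C5) per half in 14. The forward step must protonate the C1=C10 alkene, close ring B trans before H-5 can be lost from the C10 cation, end with the alkene at C8=C9, and stop at the tetracycle.

**14 to 13 to 11, through 12.** No skeletal bond is cut; the C1=C10 alkene is traced back through 13 to the C1 carbonyl of 11, which is the group that makes C5 electrophilic. The alkene must be placed toward the methyl-bearing C10 without acid, because a C5=C10 isomer would erase C5. Reduction of 11 to the alcohol and dehydration was set aside: base-induced elimination would have to remove a C10 hydrogen that is syn-axial to a C4 methyl group and competes with the C2 hydrogens. Enolisation under equilibrating conditions (12) followed by reductive removal of the sulfonate was chosen instead.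

**11 to 8 and 9.** The C5–C6 and C5'–C6' bonds are cut, at the carbon β to each carbonyl; the two cuts are equivalent by symmetry. Thirty carbons fall into one C12 bis-nucleophile (8) and two molecules of 9, a commercial C9 ring that already holds the gem-dimethyl group. The forward step must control two remote centres in the same sense by the catalyst alone, favour 1,4- over 1,2-addition at a β-carbon flanked by a quaternary carbon and an α-methyl group, and react at both ends. Two points of the design of 8 follow from this: bromide as counter-ion and an ether solution free of THF. The E geometry of both alkenes is kept for the chair closure of the last step. The meso isomer cannot be counted on to separate at the stage of 11, since its centres are eleven bonds apart and 11 is an epimer mixture at C10; crystallisation of 15 is the realistic place to remove it.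

**8 to 7 to 6.** Functional-group changes only (C–Mg from C–Br from C–OH). The forward steps must not move or isomerise the trisubstituted alkenes.

**6 to 3 and 4, through 5.** The C7–C8 and C7'–C8' bonds (alkenyl–CH2) are cut, so that two molecules of 4 supply C6 and C7 of each half with the oxygen at the right end. The C12 chain falls into a C8 core and two C2 units. The alkenyl metal 5 must be configurationally stable and react at both ends.

**3 to 1, through 2.** The two C–I bonds are traced back to a syn-hydrometalation of the two alkynes of 1, which sets both E-trisubstituted alkenes at once from a symmetrical commercial diyne. The metal must end on the methyl-bearing carbon of each alkyne. Isolating 3, in place of a one-pot transmetalation to copper, allows a minor regioisomer to be detected and removed before the chain is extended.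

## Other disconnections considered

Alternative 1: The cut is at C9–C11 and C9'–C11', which turns the bridge into a two-carbon linchpin and each half into the trans-fused ketone A1. Forward, an acetylene dianion equivalent (with CeCl3 to suppress enolisation) would add to the C9 carbonyl of two molecules of A1 to give the ynediol A2. Saturation of the triple bond and twofold loss of water toward C8 would then give the target.
- In favour: both ring systems and all four stereocentres come ready-made in an enantiopure building block. There is no meso problem, no late cationic closure and no risk to C5. On stereochemical security this plan is better than the chosen one.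
- Against: the C9 carbonyl of A1 lies between the quaternary C10 and the methyl-bearing C8 and is enolisable, so both additions are hindered, the second more so. A1 is not a catalogue compound and would need several steps of degradation from the terpenoid chiral pool. After A2 the order of events is awkward: dehydration first gives a conjugated dienyne that must be reduced only at the triple bond, and hydrogenation first opens a competing elimination toward C11.
- Comparison: structurally it joins three pieces in its key step, as the chosen plan does (equal). Mechanistically it replaces catalyst control and a cationic cyclisation by polar additions (an advantage). In step economy it is about equal after the key step and worse before it.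

Alternative 2: The cut is at the two C10–methyl bonds, with the cyclohexadiene rings traced back to the arene rings of the bibenzyl bis-amide A3, whose amide carbon is C1. Forward, dissolving-metal reduction of both benzamide rings to amide enolates and methylation at C10 under control of the prolinol-derived auxiliary would give the bis-diene A4. A4 has both quaternary centres in place and the C8=C9 alkenes already tetrasubstituted.
- In favour: the quaternary centres, the hardest in the target, would be made directly under auxiliary control, and A3 is a simple symmetrical arene. On the control of C10 and the placing of the C8=C9 alkene this plan is better than the chosen one.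
- Against: A4 contains only ring B. Ring A (C2, C3, C4 with both methyl groups, and the C4–C5 bond with a trans hydrogen at C5) must be built on twice, starting from a tertiary amide on a quaternary carbon that is hard to cleave or reduce. The isolated C5=C6 alkene offers no polarity for that annulation.
- Comparison: structurally the chosen plan buys ring A and builds ring B, whereas this plan makes ring B and must build ring A, the more laborious direction. Mechanistically both set one centre per half by reagent control and relay the other (equal in principle), but the relay from C10 to C5 is still to be devised here. In step economy this plan is clearly longer after its key step.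

Alternative 3: Each half is cut at C5–C10 and C6–C7, so that rings A and B of both halves open together and the precursor is the acyclic bis-trienal A5. Forward, a salt of a single enantiomer of 5-benzyl-2-tert-butyl-3-methylimidazolidin-4-one would turn each enal into an iminium ion, and each C7=C8–C9=C10 diene would add to its C5=C6 dienophile. This would give the tetracyclic dialdehyde A6 with C5, C6 and C10 of both halves set; the two formyl groups at C6 would then have to be removed.
- In favour: four rings, four C–C bonds and six stereocentres in one operation, the C8=C9 alkene formed in its final tetrasubstituted position, and no acid-labile stage. In bonds formed per step and in alkene placement this plan is better than the chosen one.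
- Against: the diene terminus C10 is fully substituted, so one substituent is always cis on the diene and the reactive s-cis conformer is strongly disfavoured. The new C5–C10 bond joins that carbon to one next to the C4 gem-dimethyl group. Iminium activation of an enal with a neopentyl-like β-carbon is slow. A5, with two stereodefined tetrasubstituted dienes, is itself a long synthesis, and the formyl groups serve only as activators and cost a twofold decarbonylation.
- Comparison: structurally this plan is the more ambitious (all rings in one step against none in the chosen key step). Mechanistically its stereocontrol is equal in kind (catalyst control at each half independently, with the same meso question), but the cycloaddition must overcome more steric strain than the conjugate addition. In step economy the gain in the key step is lost in making A5 and removing the formyl groups.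

Key step: step 5

Assumption: the enantiomer of the ferrocenyl diphosphine is taken to be the one that delivers the alkyl group to the Si face of C3 of 9 (priorities C2 > C4 > H), which makes both new centres R in 11; its hand is to be assigned on a model addition.

Step 1
Reactants: 1 octa-2,6-diyne
Product: 3 (2E,6E)-2,7-diiodoocta-2,6-diene, via bis(alkenylzirconocene chloride) 2 (not isolated)
Conditions: Cp2Zr(H)Cl (3 equiv), THF, rt → 50 °C; then I2, THF, 0 °C
Reagents that add atoms: iodine, II
Why: Syn-hydrozirconation of both internal alkynes; excess Cp2Zr(H)Cl and gentle warming let the alkenylzirconium regioisomers equilibrate to the one with zirconium on the less hindered, methyl-bearing carbon, and iodinolysis with retention should give the E,E-diiodide. Isolating 3 allows its regio- and stereochemical purity to be checked before the chain is extended.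

Step 2
Reactants: 3 (2E,6E)-2,7-diiodoocta-2,6-diene; 4 oxirane (two equivalents react, one at each terminus)
Product: 6 (3E,7E)-3,8-dimethyldeca-3,7-diene-1,10-diol, via dilithiodiene 5 (not isolated)
Conditions: t-BuLi (4.2 equiv), Et2O, −78 °C; 4 (3 equiv) in THF, −78 → 0 °C; H2O
Reagents that add atoms: oxirane (the second of the two equivalents that react; the first is reactant 4), C1CO1
Why: Iodine–lithium exchange at both alkenyl iodides with retention of geometry (two equivalents of t-BuLi per iodide, the second destroying t-BuI), then ring opening of one molecule of oxirane by each alkenyllithium terminus forms C7–C8 and C7'–C8' and delivers the primary alcohols. No stereocentre is formed and the trisubstituted alkenes keep their geometry.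

Step 3
Reactants: 6 (3E,7E)-3,8-dimethyldeca-3,7-diene-1,10-diol
Product: 7 (3E,7E)-1,10-dibromo-3,8-dimethyldeca-3,7-diene
Conditions: CBr4, PPh3, CH2Cl2, 0 °C
Reagents that add atoms: tetrabromomethane, BrC(Br)(Br)Br
Why: Appel bromination of the two primary homoallylic alcohols by SN2 displacement of the oxyphosphonium group; the neutral conditions leave the alkenes untouched.

Step 4
Reactants: 7 (3E,7E)-1,10-dibromo-3,8-dimethyldeca-3,7-diene
Product: 8 (3E,7E)-3,8-dimethyldeca-3,7-diene-1,10-diylbis(magnesium bromide)
Conditions: Mg turnings (I2-activated, excess), Et2O, rt, slow addition of 7; solution titrated and used at once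
Reagents that add atoms: magnesium (one atom per C–Br bond), [Mg]
Why: Direct insertion of magnesium into the two primary C–Br bonds (Grignard formation), with slow addition to limit Wurtz coupling. Ether is used in place of THF because the enantioselectivity of the following conjugate addition is expected to suffer in THF, and the solution is kept at or below room temperature so that homoallyl–cyclopropylcarbinyl equilibration cannot scramble the alkene geometry.

Step 5
Reactants: 8 (3E,7E)-3,8-dimethyldeca-3,7-diene-1,10-diylbis(magnesium bromide); 9 2,4,4-trimethylcyclohex-2-en-1-one (two equivalents react, one at each terminus)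
Product: 11 (3R,3'R)-3,3'-[(3E,7E)-3,8-dimethyldeca-3,7-diene-1,10-diyl]bis(2,4,4-trimethylcyclohexan-1-one), via bis(bromomagnesium enolate) 10 (not isolated)
Conditions: 9 (2.6 equiv), CuBr·SMe2 (10 mol %), 1-[2-(diphenylphosphanyl)ferrocenyl]ethyldicyclohexylphosphane (single enantiomer, 12 mol %), t-BuOMe, −78 °C; 8 in Et2O added over 4 h; aq. NH4Cl
Reagents that add atoms: 2,4,4-trimethylcyclohex-2-en-1-one (the second of the two equivalents that react; the first is reactant 9), CC1=CC(C)(C)CCC1=O
Why: The CuBr–diphosphine complex is transmetalated by one C–Mg terminus of 8 to a chiral alkyl complex of monovalent copper, which binds the enone alkene of 9 while magnesium activates the carbonyl oxygen. Oxidative addition gives a β-cuprio enolate of trivalent copper and reductive elimination forms C5–C6, releasing the magnesium enolate and the catalyst; the second terminus repeats the cycle to give 10, which is protonated on work-up to 11. The closest known reaction type is the CuBr/ferrocenyl-diphosphine-catalysed enantioselective conjugate addition of alkylmagnesium bromides to cyclohexenones, known separately for 2-methyl and for 4,4-dimethyl substitution. No ring is closed. C5 and C5' are set by the ligand at each terminus independently (catalyst control, no relay along the ten-carbon chain), so two matched events give the C2 isomer and one mismatch gives the meso isomer; the enantiomeric purity of the C2 isomer should thereby be raised statistically at the cost of some meso material. C10 and C10' arise on protonation as epimers and carry no information onward. The step needs 1,4- over 1,2-selectivity and complete reaction at both ends; slow addition of 8 to excess 9, low temperature, the bromide counter-ion and a THF-free ether medium are meant to secure this, helped by the fact that the β-carbon of 9 bears only hydrogen despite its quaternary neighbour.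

Step 6
Reactants: 11 (3R,3'R)-3,3'-[(3E,7E)-3,8-dimethyldeca-3,7-diene-1,10-diyl]bis(2,4,4-trimethylcyclohexan-1-one)
Product: 13 (3E,7E)-3,8-dimethyldeca-3,7-diene-1,10-diylbis[(3S)-2,4,4-trimethylcyclohex-1-ene-3,1-diyl] bis(trifluoromethanesulfonate), via bis(chloromagnesium enolate) 12 (not isolated)
Conditions: i-Pr2NMgCl (from i-PrMgCl and i-Pr2NH, slight excess of amine; 2.4 equiv), THF, 0 °C → rt; then DMPU, N-(5-chloropyridin-2-yl)bis(trifluoromethanesulfonyl)imide (2.4 equiv), 0 °C → rt; aq. NH4Cl
Reagents that add atoms: N-(5-chloropyridin-2-yl)-1,1,1-trifluoro-N-[(trifluoromethyl)sulfonyl]methanesulfonamide (one per enolate), O=S(=O)(N(c1ccc(Cl)cn1)S(=O)(=O)C(F)(F)F)C(F)(F)F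
Why: Thermodynamic enolisation with a hindered halomagnesium dialkylamide followed by enol triflate formation: the amide deprotonates reversibly, with free amine as proton shuttle, so the enolate should settle as the more substituted C1=C10 regioisomer 12, and O-sulfonylation by the N-pyridyl triflimide fixes this regiochemistry. C10 becomes trigonal, which removes the epimer mixture, and C5 is not touched (its descriptor changes from R to S only because the priorities change).

Step 7
Reactants: 13 (3E,7E)-3,8-dimethyldeca-3,7-diene-1,10-diylbis[(3S)-2,4,4-trimethylcyclohex-1-ene-3,1-diyl] bis(trifluoromethanesulfonate)
Product: 14 (3E,7E)-3,8-dimethyl-1,10-bis[(1S)-2,6,6-trimethylcyclohex-2-en-1-yl]deca-3,7-diene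
Conditions: Pd(OAc)2 (cat.), PPh3, HCO2H, Et3N, DMF, 60 °C
Reagents that add atoms: none
Why: Formate reduction of enol triflates catalysed by Pd(OAc)2/PPh3: oxidative addition of the C–O bond to zerovalent palladium, exchange of triflate for formate, loss of CO2 and C–H reductive elimination should give the C1=C10 alkene exactly where the enol double bond was. The trisubstituted chain alkenes and C5 are inert under these buffered conditions.

Step 8
Reactants: 14 (3E,7E)-3,8-dimethyl-1,10-bis[(1S)-2,6,6-trimethylcyclohex-2-en-1-yl]deca-3,7-diene
Product: 15 1,2-bis[(4aS,8aS)-2,5,5,8a-tetramethyl-3,4,4a,5,6,7,8,8a-octahydronaphthalen-1-yl]ethane (the target)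
Conditions: ClSO3H (excess), 2-nitropropane, −78 °C; quench Et3N/MeOH, −78 °C
Reagents that add atoms: none
Why: Protonation at C1 gives the tertiary C10 cation, which is captured by C9 of the E-alkene through a chair transition state (cation–olefin cyclisation, as in superacid closures of monocyclic terpenoids). With the C5–C6 bond equatorial on ring A the new C9–C10 bond also forms equatorially, which places the C10 methyl anti to H-5 (trans fusion), so C5 dictates C10. Loss of H-9 from each tertiary C8 cation should give the tetrasubstituted C8=C9 alkene.

## Compound list

1 | octa-2,6-diyne | CC#CCCC#CC | starting material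
2 | (2E,6E)-octa-2,6-diene-2,7-diylbis[chlorobis(cyclopentadienyl)zirconium] | Cl[Zr](C1C=CC=C1)(C1C=CC=C1)/C(C)=C/CC/C=C(C)/[Zr](Cl)(C1C=CC=C1)C1C=CC=C1 | intermediate
3 | (2E,6E)-2,7-diiodoocta-2,6-diene | I/C(C)=C/CC/C=C(C)/I | intermediate
4 | oxirane | C1CO1 | starting material
5 | (2Z,6Z)-octa-2,6-diene-2,7-diyldilithium (lithium trans to the chain CH2, geometry of 3 retained) | [Li]/C(C)=C/CC/C=C(C)/[Li] | intermediate
6 | (3E,7E)-3,8-dimethyldeca-3,7-diene-1,10-diol | OCC/C(C)=C/CC/C=C(C)/CCO | intermediate
7 | (3E,7E)-1,10-dibromo-3,8-dimethyldeca-3,7-diene | BrCC/C(C)=C/CC/C=C(C)/CCBr | intermediate
8 | (3E,7E)-3,8-dimethyldeca-3,7-diene-1,10-diylbis(magnesium bromide) | Br[Mg]CC/C(C)=C/CC/C=C(C)/CC[Mg]Br | intermediate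
9 | 2,4,4-trimethylcyclohex-2-en-1-one | CC1=CC(C)(C)CCC1=O | starting material
10 | bis(bromomagnesium) C1=C10 enolate of 11, (3S,3'S) | CC1=C(O[Mg]Br)CCC(C)(C)[C@@H]1CC/C(C)=C/CC/C=C(C)/CC[C@H]1C(C)(C)CCC(O[Mg]Br)=C1C | intermediate
11 | (3R,3'R)-3,3'-[(3E,7E)-3,8-dimethyldeca-3,7-diene-1,10-diyl]bis(2,4,4-trimethylcyclohexan-1-one), epimers at C2 and C2' | CC1C(=O)CCC(C)(C)[C@@H]1CC/C(C)=C/CC/C=C(C)/CC[C@H]1C(C)(C)CCC(=O)C1C | intermediate
12 | bis(chloromagnesium) C1=C10 enolate of 11, (3S,3'S) | CC1=C(O[Mg]Cl)CCC(C)(C)[C@@H]1CC/C(C)=C/CC/C=C(C)/CC[C@H]1C(C)(C)CCC(O[Mg]Cl)=C1C | intermediate
13 | (3E,7E)-3,8-dimethyldeca-3,7-diene-1,10-diylbis[(3S)-2,4,4-trimethylcyclohex-1-ene-3,1-diyl] bis(trifluoromethanesulfonate) | CC1=C(OS(=O)(=O)C(F)(F)F)CCC(C)(C)[C@@H]1CC/C(C)=C/CC/C=C(C)/CC[C@H]1C(C)(C)CCC(OS(=O)(=O)C(F)(F)F)=C1C | intermediate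
14 | (3E,7E)-3,8-dimethyl-1,10-bis[(1S)-2,6,6-trimethylcyclohex-2-en-1-yl]deca-3,7-diene | CC1=CCCC(C)(C)[C@@H]1CC/C(C)=C/CC/C=C(C)/CC[C@H]1C(C)(C)CCC=C1C | intermediate
15 | 1,2-bis[(4aS,8aS)-2,5,5,8a-tetramethyl-3,4,4a,5,6,7,8,8a-octahydronaphthalen-1-yl]ethane | CC1=C(CCC2=C(C)CC[C@H]3C(C)(C)CCC[C@]23C)[C@@]2(C)CCCC(C)(C)[C@@H]2CC1 | target

Total step count: 8. Longest linear sequence: 8 steps (1 to 15); 4 and 9 are commercial and enter directly.

## Least certain steps and fallbacks

**Step 5 (key step).** Conjugate addition at a β-carbon flanked by a quaternary carbon and an α-methyl group may be slow, which would let uncatalysed 1,2-addition and incomplete reaction at the second terminus compete. Facial selectivity lower than on the simpler enones would produce the meso diastereomer, which is not expected to separate before 15. The fallback moves the stereochemical information into an allylic alcohol and transfers it by a directed substitution. It sets out from 9 and 8. Corey–Bakshi–Shibata reduction of 9 with (S)-1-methyl-3,3-diphenyltetrahydro-1H,3H-pyrrolo[1,2-c][1,3,2]oxazaborole and BH3·SMe2 should give (R)-2,4,4-trimethylcyclohex-2-en-1-ol F1. Esterification with 2-(diphenylphosphanyl)benzoic acid (DCC, DMAP) would give (R)-2,4,4-trimethylcyclohex-2-en-1-yl 2-(diphenylphosphanyl)benzoate F2. Treatment of two equivalents of F2 with 8 and CuBr·SMe2 in Et2O should deliver each alkyl terminus, directed by the phosphane, syn to the leaving group in an SN2' substitution at C5. This shifts the alkene to C1=C10 and transfers the carbinol configuration to C5 (S). The fallback comes back to the route at 14 and bypasses 11, 12 and 13.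

**Step 8.** Three processes threaten it.
- Loss of H-5 from the C10 cation and reprotonation before ring closure would erode the C5 configuration. This is best assessed on a one-ring model before the two-directional run.
- Unselective proton loss from the C8 cations would leave double-bond isomers.
- Once one alkene has formed, cation–olefin attack between the two halves, or hydride and methyl shifts, would lead past the tetracycle.

The fallback separates ring closure from alkene placement. It sets out from 14: the closure would be run for a short contact time and quenched cold into base, accepting the kinetic mixture of double-bond isomers. Its principal component is expected to be 1,2-bis[(1S,4aS,8aS)-2,5,5,8a-tetramethyl-1,4,4a,5,6,7,8,8a-octahydronaphthalen-1-yl]ethane F3 (the Δ7,Δ7' isomer, with exocyclic isomers beside it). The mixture would then be converged by a separate isomerisation with catalytic iodine in benzene at room temperature, conditions under which the tetrasubstituted position is favoured and a second closure between the halves is not expected. It comes back to the route at 15.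

**Step 6.** Incomplete equilibration would leave some of the less substituted enolate and hence a C1=C2 triflate, and O-sulfonylation of the hindered magnesium enolate may be sluggish. The fallback uses the enolate at the moment the conjugate addition forms it, when its regiochemistry is defined by the mechanism. It sets out from 8 and 9: at the end of the addition of step 5, DMPU and the N-pyridyl triflimide would be added to the cold solution of 10 before any proton source. It comes back to the route at 13, leaves out 11 and 12 and makes no new compound.

**Step 2.** Incomplete double iodine–lithium exchange, protonation of one alkenyllithium terminus, or slow opening of oxirane by the α-methyl alkenyllithium would give mono-functionalised chains. The fallback builds the two-carbon ends by cross-coupling and hydroboration. It sets out from 3: twofold Suzuki–Miyaura coupling with vinylboronic acid pinacol ester (Pd(PPh3)4, aq. K2CO3, THF) should give (3E,7E)-3,8-dimethyldeca-1,3,7,9-tetraene F4. Hydroboration of the two terminal vinyl groups with 9-BBN and oxidation (NaOH, H2O2) comes back to the route at 6.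

## Further compounds

F1 | step 5 | (R)-2,4,4-trimethylcyclohex-2-en-1-ol | CC1=CC(C)(C)CC[C@H]1O
F2 | step 5 | (R)-2,4,4-trimethylcyclohex-2-en-1-yl 2-(diphenylphosphanyl)benzoate | CC1=CC(C)(C)CC[C@H]1OC(=O)c1ccccc1P(c1ccccc1)c1ccccc1
F3 | step 8 | 1,2-bis[(1S,4aS,8aS)-2,5,5,8a-tetramethyl-1,4,4a,5,6,7,8,8a-octahydronaphthalen-1-yl]ethane | CC1=CC[C@H]2C(C)(C)CCC[C@]2(C)[C@H]1CC[C@H]1C(C)=CC[C@H]2C(C)(C)CCC[C@]12C
F0 | step 6 | none | none
F4 | step 2 | (3E,7E)-3,8-dimethyldeca-1,3,7,9-tetraene | C=C/C(C)=C/CC/C=C(C)/C=C
A1 | alternative 1 | (2R,4aS,8aS)-2,5,5,8a-tetramethyloctahydronaphthalen-1(2H)-one | O=C1[C@H](C)CC[C@H]2C(C)(C)CCC[C@]12C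
A2 | alternative 1 | C2-symmetric 9,9'-ynediol, 1,1'-(ethyne-1,2-diyl)bis(2,5,5,8a-tetramethyldecahydronaphthalen-1-ol) with axial alkynyl groups | O[C@@]1(C#C[C@]2(O)[C@H](C)CC[C@H]3C(C)(C)CCC[C@]23C)[C@H](C)CC[C@H]2C(C)(C)CCC[C@]12C
A3 | alternative 2 | 1,2-bis{2-methyl-6-[(S)-2-(methoxymethyl)pyrrolidine-1-carbonyl]phenyl}ethane | C(Cc1c(C)cccc1C(=O)N1CCC[C@H]1COC)c1c(C)cccc1C(=O)N1CCC[C@H]1COC
A4 | alternative 2 | 1,2-bis{(6S)-2,6-dimethyl-6-[(S)-2-(methoxymethyl)pyrrolidine-1-carbonyl]cyclohexa-1,4-dien-1-yl}ethane (quaternary C10 and C10') | C(CC1=C(C)CC=C[C@]1(C)C(=O)N1CCC[C@H]1COC)C1=C(C)CC=C[C@]1(C)C(=O)N1CCC[C@H]1COC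
A5 | alternative 3 | (2E,8E,12E,18E)-4,4,8,13,17,17-hexamethyl-9,12-di(prop-1-en-2-yl)icosa-2,8,12,18-tetraenedial | O=C/C=C/C(C)(C)CCC/C(C)=C(\CC/C(=C(C)\CCCC(C)(C)/C=C/C=O)C(C)=C)C(C)=C
A6 | alternative 3 | tetracyclic diene dialdehyde with formyl groups on C6 and C6' | C(CC1=C(C)C[C@H](C=O)[C@H]2C(C)(C)CCC[C@]12C)C1=C(C)C[C@H](C=O)[C@H]2C(C)(C)CCC[C@]12C
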